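**Retrosynthetic overview**
1. Target 23 is (14S)-labda-7,13(16)-diene-14,15-diyl diacetate. Late stage: diacetate from the acetonide diol; the C17 methyl and the C7=C8 bond from the C7-enol triflate of an 8-ketone; side chain C12–C16 by Hosomi–Sakurai addition of chiral-pool allylsilane 16 to enone 13 (drim-9(11)-en-8-one).
2. Key disconnection C5–C6: ring B (C5–C6–C7–C8–C9–C10) comes from vinylcyclobutanol 11 by alkoxy-radical cleavage of the cyclobutane bond C8–C5 and re-bonding of C5 to the vinyl terminus C6 (strain-release two-carbon ring expansion).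
3. Enabling feature: C8, C9, C10 and C5 of ring B can be tied into a four-membered ring once C8 is a carbinol carbon. C8 returns as the ketone that later becomes C8(CH3)=C7, and the exocyclic C9=C11 bond (the future side-chain attachment) forbids cleavage toward C9.
4. The cyclobutane comes from an auxiliary-controlled keteniminium [2+2] cycloaddition on 1,3,3-trimethylcyclohexene, which forms C8–C5 and C9–C10 and sets the C10 quaternary centre.
5. Ring order: ring A (from 2,2,6-trimethylcyclohexanone), then the fused cyclobutane, then ring B.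

Key step: step 7

Remark on numbering: labdane numbering is used for all intermediates (ring A = C1–C5, C10; ring B = C5–C10; side chain C11–C16; C17 on C8; C18 and C19 on C4; C20 on C10).
Remark on the auxiliary: the sense of induction in step 4 is not assigned in advance; the rest of the route is the same whichever enantiomer of amide 6 delivers the (1R,6R)-cyclobutanone 9.

**Step 1**
Reactants: 1 (±)-2,2,6-trimethylcyclohexanone
Product: 3 2,6,6-trimethylcyclohex-1-en-1-yl trifluoromethanesulfonate, via lithium enolate 2 (not isolated)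
Conditions: LiN(iPr)2, THF, −78 → 0 °C; then PhNTf2, 0 °C → rt
Reagents that add atoms: N-phenylbis(trifluoromethanesulfonimide), O=S(=O)(N(c1ccccc1)S(=O)(=O)C(F)(F)F)C(F)(F)F
Why: The ketone has a single enolisable α-hydrogen, so one enolate forms and is O-sulfonylated (enol triflate formation); the stereocentre of 1 is erased.

**Step 2**
Reactants: 3 2,6,6-trimethylcyclohex-1-en-1-yl trifluoromethanesulfonate
Product: 4 1,3,3-trimethylcyclohex-1-ene
Conditions: Pd(OAc)2 (cat.), PPh3, Bu3N, HCO2H, DMF, 60 °C
Reagents that add atoms: none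
Why: Palladium-catalysed formate reduction of an enol triflate (oxidative addition to zerovalent palladium, formate-to-hydride exchange with loss of CO2, reductive elimination) should replace OTf by H without moving the double bond; no stereocentre is involved.

**Step 3**
Reactants: 5 trans-2,5-dimethylpyrrolidine
Product: 6 1-(trans-2,5-dimethylpyrrolidin-1-yl)ethan-1-one
Conditions: Ac2O, Et3N, CH2Cl2, 0 °C → rt
Reagents that add atoms: acetic anhydride, CC(=O)OC(C)=O
Why: Plain N-acetylation of a secondary amine (acyl substitution); the two auxiliary stereocentres are untouched.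

**Step 4**
Reactants: 4 1,3,3-trimethylcyclohex-1-ene; 6 1-(trans-2,5-dimethylpyrrolidin-1-yl)ethan-1-one, using the enantiomer that gives (1R,6R)-9
Product: 9 (1R,6R)-1,5,5-trimethylbicyclo[4.2.0]octan-7-one, via keteniminium triflate 7 (not isolated), via cyclobutaniminium triflate 8 (not isolated)
Conditions: Tf2O, 2,6-di-tert-butyl-4-methylpyridine, ClCH2CH2Cl, −20 → 80 °C; then H2O, 80 °C
Reagents that add atoms: water, O
Why: Keteniminium–alkene [2+2] cycloaddition: the electrophilic central carbon of 7 bonds to the less substituted alkene carbon C5 while charge builds at tertiary C10, which closes onto the CH2 terminus to give the necessarily cis-fused iminium 8 (hydrolysed to 9); the C2-symmetric pyrrolidine differentiates the two alkene faces and so sets C10, whereas C5 is only provisional and is reset in step 7.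

**Step 5**
Reactants: 9 (1R,6R)-1,5,5-trimethylbicyclo[4.2.0]octan-7-one
Product: 10 (1S,6R)-1,5,5-trimethyl-8-methylidenebicyclo[4.2.0]octan-7-one
Conditions: (CH2O)n, iPr2NH2+ CF3CO2−, CF3CO2H (cat.), THF, 65 °C
Reagents that add atoms: formaldehyde (from paraformaldehyde), C=O
Why: Mannich-type α-methylenation (aminomethylation then β-elimination) can end in a C=CH2 group only at C9, the sole α-CH2 of the cyclobutanone; no new stereocentre is formed.

**Step 6**
Reactants: 10 (1S,6R)-1,5,5-trimethyl-8-methylidenebicyclo[4.2.0]octan-7-one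
Product: 11 (1S,6R,7R)-7-ethenyl-1,5,5-trimethyl-8-methylidenebicyclo[4.2.0]octan-7-ol
Conditions: CH2=CHMgBr, CeCl3, THF, −78 °C
Reagents that add atoms: vinylmagnesium bromide, C=C[Mg]Br
Why: Cerium-mediated 1,2-addition to the enone carbonyl (CeCl3 suppresses conjugate addition and enolisation) should occur from the convex face away from ring A; the new carbinol centre is destroyed in step 7, so its configuration is of no consequence.

**Step 7**
Reactants: 11 (1S,6R,7R)-7-ethenyl-1,5,5-trimethyl-8-methylidenebicyclo[4.2.0]octan-7-ol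
Product: 13 (4aS,8aS)-5,5,8a-trimethyl-1-methylideneoctahydronaphthalen-2(1H)-one (drim-9(11)-en-8-one), via ring-opened C5 radical 12 (not isolated)
Conditions: [Ir(dF(CF3)ppy)2(5,5'-d(CF3)bpy)]PF6 (2 mol %), 2,4,6-collidine, PhCF3 (0.02 M), blue LEDs, rt
Reagents that add atoms: none
Why: The excited trivalent iridium photocatalyst and collidine remove the hydroxyl hydrogen of 11 by proton-coupled electron transfer, the alkoxy radical cleaves the strained C8–C5 bond (β-scission) to give secondary radical 12 carrying a cross-conjugated divinyl ketone, C5 adds to the vinyl terminus C6, and the α-keto radical at C7 is reduced by the divalent iridium species and protonated, so the step is a redox-neutral isomerisation. The closest known reaction type is the photocatalytic two-carbon ring expansion of 1-alkenylcycloalkanols by alkoxy-radical β-scission and endo recombination with the unveiled enone. Ring B closes in the 6-endo-trig mode, preferred over 5-exo attack at C7 because the nucleophilic alkyl radical is polarity-matched with the β-carbon of the vinyl ketone. C5 is the only stereocentre made: the cis fusion of the cyclobutane is erased at the planar radical, and C6 should bond through a chair-like transition state that keeps C6 and C9 equatorial on ring A (C10 methyl axial), which leads to the trans-decalin, while C10 is not touched. The step needs cleavage toward C5 and not toward C9, and the exocyclic C9=C11 bond secures this because expulsion of an sp2 carbon would give a vinyl radical; the same group later serves as the acceptor for the side chain.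

**Step 8**
Reactants: 14 methyl (4R)-2,2-dimethyl-1,3-dioxolane-4-carboxylate
Product: 16 {2-[(4S)-2,2-dimethyl-1,3-dioxolan-4-yl]prop-2-en-1-yl}trimethylsilane, via bis(silylmethyl) carbinol 15 (not isolated)
Conditions: Me3SiCH2MgCl (3 equiv), CeCl3, THF, −78 °C → rt; then SiO2, CH2Cl2, rt
Reagents that add atoms: (trimethylsilyl)methylmagnesium chloride, C[Si](C)(C)C[Mg]Cl
Why: Twofold addition of the weakly basic cerium-modified Grignard reagent to the ester should give carbinol 15 without epimerising the α-alkoxy centre, and acid-promoted Peterson elimination on silica releases the 2-substituted allylsilane; the stereocentre comes from the chiral pool and only its descriptor changes (R to S by the priority rules).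

**Step 9**
Reactants: 13 (4aS,8aS)-5,5,8a-trimethyl-1-methylideneoctahydronaphthalen-2(1H)-one; 16 {2-[(4S)-2,2-dimethyl-1,3-dioxolan-4-yl]prop-2-en-1-yl}trimethylsilane
Product: 18 (1R,4aS,8aS)-1-{3-[(4S)-2,2-dimethyl-1,3-dioxolan-4-yl]but-3-en-1-yl}-5,5,8a-trimethyloctahydronaphthalen-2(1H)-one, via trichlorotitanium enolate 17 (not isolated)
Conditions: TiCl4, CH2Cl2, −78 °C; aq. NaHCO3; then NaOMe (cat.), MeOH, rt
Reagents that add atoms: none
Why: Hosomi–Sakurai conjugate allylation: the TiCl4-activated enone is attacked at the unhindered methylidene carbon C11 by the alkene terminus of the allylsilane (SE2′, loss of Me3SiCl), which forms C11–C12 and the C13=C16 methylidene in one event; C9 is set on protonation and methoxide equilibration to the equatorial (β) side chain next to the axial C10 methyl, and C14 is untouched.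

**Step 10**
Reactants: 18 (1R,4aS,8aS)-1-{3-[(4S)-2,2-dimethyl-1,3-dioxolan-4-yl]but-3-en-1-yl}-5,5,8a-trimethyloctahydronaphthalen-2(1H)-one
Product: 20 (1R,4aS,8aS)-1-{3-[(4S)-2,2-dimethyl-1,3-dioxolan-4-yl]but-3-en-1-yl}-5,5,8a-trimethyl-1,4,4a,5,6,7,8,8a-octahydronaphthalen-2-yl trifluoromethanesulfonate, via potassium enolate 19 (not isolated)
Conditions: KN(SiMe3)2, THF, −78 °C; then PhNTf2, −78 → 0 °C
Reagents that add atoms: N-phenylbis(trifluoromethanesulfonimide), O=S(=O)(N(c1ccccc1)S(=O)(=O)C(F)(F)F)C(F)(F)F
Why: Kinetic deprotonation should occur at the C7 methylene and not at the hindered tertiary C9–H, and O-triflation of enolate 19 (enol triflate formation) fixes the double bond at C7=C8 without touching C9.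

**Step 11**
Reactants: 20 the C7-enol triflate
Product: 21 (4S)-2,2-dimethyl-4-{4-[(1S,4aS,8aS)-2,5,5,8a-tetramethyl-1,4,4a,5,6,7,8,8a-octahydronaphthalen-1-yl]but-1-en-2-yl}-1,3-dioxolane
Conditions: MeMgBr, Fe(acac)3 (5 mol %), THF/NMP, −30 °C
Reagents that add atoms: methylmagnesium bromide, C[Mg]Br
Why: Iron-catalysed cross-coupling of an alkenyl triflate with a Grignard reagent installs the C17 methyl on C8 with retention of the double-bond position; no stereocentre is affected.

**Step 12**
Reactants: 21 the acetonide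
Product: 22 (2S)-3-methylidene-5-[(1S,4aS,8aS)-2,5,5,8a-tetramethyl-1,4,4a,5,6,7,8,8a-octahydronaphthalen-1-yl]pentane-1,2-diol
Conditions: AcOH/H2O (4:1), 40 °C
Reagents that add atoms: none
Why: Acid-catalysed acetal hydrolysis removes the isopropylidene group under conditions that should leave the trisubstituted and 1,1-disubstituted alkenes alone; C14 is untouched.

**Step 13**
Reactants: 22 the diol
Product: 23 (14S)-labda-7,13(16)-diene-14,15-diyl diacetate (target)
Conditions: Ac2O, pyridine, DMAP (cat.), CH2Cl2, rt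
Reagents that add atoms: acetic anhydride, CC(=O)OC(C)=O
Why: DMAP-catalysed acylation esterifies the primary and the secondary allylic hydroxyl; no stereocentre is affected.

**Compound list**
1 | (±)-2,2,6-trimethylcyclohexanone | CC1CCCC(C)(C)C1=O | starting material
2 | lithium 2,6,6-trimethylcyclohex-1-en-1-olate | [Li+].CC1=C([O-])C(C)(C)CCC1 | intermediate
3 | 2,6,6-trimethylcyclohex-1-en-1-yl trifluoromethanesulfonate | CC1=C(OS(=O)(=O)C(F)(F)F)C(C)(C)CCC1 | intermediate
4 | 1,3,3-trimethylcyclohex-1-ene | CC1=CC(C)(C)CCC1 | intermediate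
5 | trans-2,5-dimethylpyrrolidine (single enantiomer; the SMILES of 5–8 omit the configuration of the auxiliary stereocentres) | CC1CCC(C)N1 | starting material
6 | 1-(trans-2,5-dimethylpyrrolidin-1-yl)ethan-1-one | CC1CCC(C)N1C(C)=O | intermediate
7 | trans-1-ethenylidene-2,5-dimethylpyrrolidin-1-ium trifluoromethanesulfonate | CC1CCC(C)[N+]1=C=C.[O-]S(=O)(=O)C(F)(F)F | intermediate
8 | trans-2,5-dimethyl-1-[(1R,6R)-1,5,5-trimethylbicyclo[4.2.0]octan-7-ylidene]pyrrolidin-1-ium trifluoromethanesulfonate (cis-fused) | CC1CCC(C)[N+]1=C1C[C@@]2(C)CCCC(C)(C)[C@@H]12.[O-]S(=O)(=O)C(F)(F)F | intermediate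
9 | (1R,6R)-1,5,5-trimethylbicyclo[4.2.0]octan-7-one (cis-fused) | O=C1C[C@@]2(C)CCCC(C)(C)[C@@H]12 | intermediate
10 | (1S,6R)-1,5,5-trimethyl-8-methylidenebicyclo[4.2.0]octan-7-one | C=C1C(=O)[C@@H]2C(C)(C)CCC[C@]12C | intermediate
11 | (1S,6R,7R)-7-ethenyl-1,5,5-trimethyl-8-methylidenebicyclo[4.2.0]octan-7-ol | C=C[C@]1(O)C(=C)[C@@]2(C)CCCC(C)(C)[C@@H]12 | intermediate
12 | (6R)-2,2,6-trimethyl-6-(3-oxopenta-1,4-dien-2-yl)cyclohexyl radical | C=CC(=O)C(=C)[C@@]1(C)CCCC(C)(C)[CH]1 | intermediate
13 | (4aS,8aS)-5,5,8a-trimethyl-1-methylideneoctahydronaphthalen-2(1H)-one (drim-9(11)-en-8-one, trans-fused) | C=C1C(=O)CC[C@H]2C(C)(C)CCC[C@]12C | intermediate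
14 | methyl (4R)-2,2-dimethyl-1,3-dioxolane-4-carboxylate | COC(=O)[C@H]1COC(C)(C)O1 | starting material
15 | 2-[(4R)-2,2-dimethyl-1,3-dioxolan-4-yl]-1,3-bis(trimethylsilyl)propan-2-ol | C[Si](C)(C)CC(O)(C[Si](C)(C)C)[C@H]1COC(C)(C)O1 | intermediate
16 | {2-[(4S)-2,2-dimethyl-1,3-dioxolan-4-yl]prop-2-en-1-yl}trimethylsilane | C=C(C[Si](C)(C)C)[C@H]1COC(C)(C)O1 | intermediate
17 | trichloro{[(4aS,8aS)-1-{3-[(4S)-2,2-dimethyl-1,3-dioxolan-4-yl]but-3-en-1-yl}-5,5,8a-trimethyl-3,4,4a,5,6,7,8,8a-octahydronaphthalen-2-yl]oxy}titanium | C=C(CCC1=C(O[Ti](Cl)(Cl)Cl)CC[C@H]2C(C)(C)CCC[C@]12C)[C@H]3COC(C)(C)O3 | intermediate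
18 | (1R,4aS,8aS)-1-{3-[(4S)-2,2-dimethyl-1,3-dioxolan-4-yl]but-3-en-1-yl}-5,5,8a-trimethyloctahydronaphthalen-2(1H)-one | C=C(CC[C@H]1C(=O)CC[C@H]2C(C)(C)CCC[C@]12C)[C@H]3COC(C)(C)O3 | intermediate
19 | potassium (1R,4aS,8aS)-1-{3-[(4S)-2,2-dimethyl-1,3-dioxolan-4-yl]but-3-en-1-yl}-5,5,8a-trimethyl-1,4,4a,5,6,7,8,8a-octahydronaphthalen-2-olate | [K+].C=C(CC[C@H]1C([O-])=CC[C@H]2C(C)(C)CCC[C@]12C)[C@H]3COC(C)(C)O3 | intermediate
20 | (1R,4aS,8aS)-1-{3-[(4S)-2,2-dimethyl-1,3-dioxolan-4-yl]but-3-en-1-yl}-5,5,8a-trimethyl-1,4,4a,5,6,7,8,8a-octahydronaphthalen-2-yl trifluoromethanesulfonate | C=C(CC[C@H]1C(OS(=O)(=O)C(F)(F)F)=CC[C@H]2C(C)(C)CCC[C@]12C)[C@H]3COC(C)(C)O3 | intermediate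
21 | (4S)-2,2-dimethyl-4-{4-[(1S,4aS,8aS)-2,5,5,8a-tetramethyl-1,4,4a,5,6,7,8,8a-octahydronaphthalen-1-yl]but-1-en-2-yl}-1,3-dioxolane | C=C(CC[C@H]1C(C)=CC[C@H]2C(C)(C)CCC[C@]12C)[C@H]3COC(C)(C)O3 | intermediate
22 | (2S)-3-methylidene-5-[(1S,4aS,8aS)-2,5,5,8a-tetramethyl-1,4,4a,5,6,7,8,8a-octahydronaphthalen-1-yl]pentane-1,2-diol | C=C(CC[C@H]1C(C)=CC[C@H]2C(C)(C)CCC[C@]12C)[C@@H](CO)O | intermediate
23 | (14S)-labda-7,13(16)-diene-14,15-diyl diacetate | C=C(CC[C@H]1C(C)=CC[C@H]2C(C)(C)CCC[C@]12C)[C@@H](COC(C)=O)OC(C)=O | target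

**Step count and risks**

Total step count: 13. Longest linear sequence: 11 (steps 1, 2, 4, 5, 6, 7, 9, 10, 11, 12, 13; steps 3 and 8 are side branches).

Steps most likely to fail:

1. Step 7. C6 may bond to the less hindered α-face of the planar C5 radical (the β-face is flanked by the axial methyls on C4 and C10), which would give the cis ring fusion, and the radical may be reduced before it cyclises. The fallback sets out from 10 and comes back at 18; it defers the C5 stereocentre to a hydrogen-atom transfer. Deprotonation of 10 at its only α-hydrogen (C5) with LiN(SiMe3)2 and chlorination with N-chlorosuccinimide should give the 5-chloro cyclobutanone F1. Addition of CH2=CHMgBr/CeCl3 gives the chloro carbinol F2. The same photocatalytic ring expansion, now through a chlorine-stabilised C5 radical, gives the 5-chloro enone F3, whose C5 configuration does not matter. Sakurai addition of 16 (TiCl4, −78 °C) gives the chloro ketone F4. Radical dechlorination (Bu3SnH, AIBN, toluene, 80 °C) generates the bicyclic tertiary C5 radical, which should take hydrogen on the open α-face; methoxide equilibration at C9 then gives 18.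

2. Step 4. The tertiary cation formed on attack at C5 may lose a proton (ene-type acylation) instead of closing the four-membered ring, the neopentyl-type alkene carbon may react slowly, and the auxiliary may discriminate the alkene faces poorly. The fallback sets out from 4 and comes back at 9. A Lewis-acid-catalysed enantioselective allenoate–alkene [2+2] cycloaddition of 4 with 2,2,2-trifluoroethyl buta-2,3-dienoate (chiral diphenylprolinol-derived oxazaborolidine activated by AlBr3, CH2Cl2, −78 → −20 °C) should give the cyclobutylidene acetate F5 with the same regiochemistry. Ozonolysis with Me2S work-up then cleaves the exocyclic alkene to 9.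

3. Step 5. The strained α-methylidene cyclobutanone may oligomerise or add the secondary amine in a conjugate sense under the warm acidic conditions. The fallback sets out from 9 and comes back at 10; it releases the enone only in the last, cold operation. The kinetic lithium enolate of 9 at C9 (LiN(SiMe3)2, THF, −78 °C) is aminomethylated with Eschenmoser's salt to the Mannich base F6. Quaternisation with MeI gives the ammonium iodide F7, and Hofmann-type elimination with DBU at 0 °C gives 10.

**Further compounds**
F1 | step 7 | (1R,6S)-6-chloro-1,5,5-trimethyl-8-methylidenebicyclo[4.2.0]octan-7-one (chlorine on C5, cis-fused) | C=C1C(=O)[C@]2(Cl)C(C)(C)CCC[C@]12C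
F2 | step 7 | (1R,6S)-6-chloro-7-ethenyl-1,5,5-trimethyl-8-methylidenebicyclo[4.2.0]octan-7-ol (carbinol epimers) | C=CC1(O)C(=C)[C@@]2(C)CCCC(C)(C)[C@@]12Cl
F3 | step 7 | (8aR)-4a-chloro-5,5,8a-trimethyl-1-methylideneoctahydronaphthalen-2(1H)-one (either C4a epimer) | C=C1C(=O)CCC2(Cl)C(C)(C)CCC[C@]12C
F4 | step 7 | (8aR)-4a-chloro-1-{3-[(4S)-2,2-dimethyl-1,3-dioxolan-4-yl]but-3-en-1-yl}-5,5,8a-trimethyloctahydronaphthalen-2(1H)-one (epimers at C1 and C4a) | C=C(CCC1C(=O)CCC2(Cl)C(C)(C)CCC[C@]12C)[C@H]3COC(C)(C)O3
F5 | step 4 | 2,2,2-trifluoroethyl (2E)-2-[(1R,6R)-1,5,5-trimethylbicyclo[4.2.0]octan-7-ylidene]acetate | O=C(OCC(F)(F)F)/C=C1\C[C@@]2(C)CCCC(C)(C)[C@@H]12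
F6 | step 5 | (1S,6R)-8-[(dimethylamino)methyl]-1,5,5-trimethylbicyclo[4.2.0]octan-7-one (C8 epimers) | CN(C)CC1C(=O)[C@@H]2C(C)(C)CCC[C@]12C
F7 | step 5 | N,N,N-trimethyl-1-[(1S,6R)-1,5,5-trimethyl-7-oxobicyclo[4.2.0]octan-8-yl]methanaminium iodide | C[N+](C)(C)CC1C(=O)[C@@H]2C(C)(C)CCC[C@]12C.[I-]
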